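(All runs are calculated for substances that don't exist; scatter was added.)

Target and dissolved substrate are the two peaks that show how far the solid substrate has got in the blue flask, which is also the flask asked about.

common to all: solid substrate 0.013 M; gas 0.43 mM (held)

| run | remark | time |
|---|---|---|
| blue | the very flask that is asked about, followed so far |  |
| flask |  | 3.0 min |

blue run (percent of the solid substrate charged)

| time / s | target / % | dissolved substrate / % |
|---|---|---|
| 10.0 | 1.2 | 5.7 |
| 20.0 | 5.2 | 6.3 |
| 25.0 | 10.4 | 9.5 |
| 40.0 | 14.6 | 12.3 |

(standard deviation of a reading: 1 percentage point)

- as a solid, counted per litre of solution: solid substrate
- at the start none of reagent is dissolved
- reactions considered so far: target <-> isomer of the product; solid substrate <-> dissolved substrate; dissolved substrate + reagent <-> target; gas <-> reagent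
- at the start none of the solid substrate is in solution
- dissolved substrate means what is dissolved; the solid is not counted in it

- amount of target at 3.0 min, in percent of the solid substrate charged
- concentration of dissolved substrate in solution at 50 s, in percent of saturation
- the change that raises the amount of target at 3.0 min, in percent of the solid substrate charged most ("none" if none brings more than 2 percentage points) (north / east / south-east / north-west / none)
- amount of target at 3.0 min, in percent of the solid substrate charged, after north-west

- north: doubling the saturation concentration of gas, all else as stated
- east: doubling the transfer coefficient of the gas, all else as stated
- south-east: doubling the dissolution coefficient of the solid substrate, all else as stated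
- north-west: doubling the solubility of the solid substrate, all else as stated

At 40.0 s the readings give 1.19. This split, target divided by dissolved substrate at one moment, is the number to carry, with the scatter of 1 percentage point in each reading behind it.

Turn the question round. This reckoning takes it that south-east or north-west can beat a change on the gas side where dissolved substrate is taken up as it arrives, which means a split far above one. The blue flask stands at 1.19: target is 54.3 % of the two peaks together, and the rest stands unreacted in solution. More solid in solution adds to that pool, so this reckoning sets south-east and north-west aside; the split cannot part north from east, and north is this reckoning's choice between the two.

The two peaks also give a pace. At that pace the charge passes in 2.48 min, shorter than 3.0 min. So this reckoning puts target at 54.3 % of the charge, less whatever the isomer of the product takes.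

The forecast gives 55 %, 40 %, north and 60 %, on its reading of “limitation by gas supply”.

The flask gives 41.1 %, below the reckoned share, and 23.6 %. Its best change is north, with a gain of 9.5 points against 0.78 points for east, with reagent at 92.4 % of saturation at 1.50 min, and north-west gives 38.9 %. Its split at 3.0 min is 1.44.

    target ⇌ isomer of the product (K = 14.0, k = 0.00590 /s)
    solid substrate ⇌ dissolved substrate, rate k2*(cs2 - [dissolved substrate]) while solid is left; crystals form when [dissolved substrate] > cs2 (solubility = 7.70 mM, k = 0.0130 /s)
    dissolved substrate + reagent ⇌ target (K = 4000 /M, k = 300 /M/s)
    gas ⇌ reagent, rate k4*(csat - [reagent]) (kL = 1.50 /s)

The crawl of solid substrate into solution is at most the largest single effect on dissolved substrate at 50 s, not the main reason: in the run without that crawl, dissolved substrate stands at 58.5 % of saturation against 23.6 %, and north is no longer best.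

In the neighbour flask read at 50 s, the carried split times its dissolved substrate of 14.0 % gives 16.7 % of target. That flask holds 16.7 %.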